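Ring C is opened at the C2–C3 bond. C2, the unsubstituted CH between O1 and C3, is treated as the methyl of an aryl methyl ether. Because ring A carries oxygen on both carbons flanking C4a (C8a–O1 and C5–O), a 2,6-dimethoxyaryl ketone presents two equivalent methoxy groups. A dirhodium carbenoid generated at C3 from an α-aryl-α-diazo ketone inserts into a methoxy C–H bond, which forms C2–C3 and closes ring C as an isoflavanone in one operation; the unused methoxy group becomes the 5-oxygen. The precursor is the diazo deoxybenzoin 12, with rings A, B and D complete and both phenols masked as pivalates.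

Key step: step 8

Remark: isoflavone numbering is used (rings A and C are the chromone, ring B the aryl group at C3, ring D the dimethylpyran); 13 is made and used as the racemate, because its only stereocentre (C3) becomes trigonal in step 9 and the target is achiral.

Step 1
Reactants: 1 4-bromoresorcinol (4-bromobenzene-1,3-diol); 2 3-methylbut-2-enoic acid
Product: 3 6-bromo-7-hydroxy-2,2-dimethylchroman-4-one
Conditions: P2O5/MeSO3H (Eaton's reagent), 70 °C
Reagents that add atoms: none
Why: Friedel–Crafts acylation of 1 at C6 (the unhindered position para to one hydroxyl and ortho to the other) followed by intramolecular oxa-Michael addition of the ortho hydroxyl is the standard one-pot chromanone annulation of resorcinols and places bromine at C6 next to the free 7-hydroxyl.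

Step 2
Reactants: 3 6-bromo-7-hydroxy-2,2-dimethylchroman-4-one
Product: 4 6-bromo-2,2-dimethyl-7-(triisopropylsilyloxy)chroman-4-one
Conditions: TIPSCl, imidazole, DMF, rt
Reagents that add atoms: triisopropylsilyl chloride, CC(C)[Si](Cl)(C(C)C)C(C)C
Why: Imidazole-promoted O-silylation of the phenol gives a triisopropylsilyl ether that should tolerate borohydride, aqueous acid and tert-butoxide and removes the acidic proton that would slow ketone reduction.

Step 3
Reactants: 4 6-bromo-2,2-dimethyl-7-(triisopropylsilyloxy)chroman-4-one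
Product: 6 6-bromo-2,2-dimethyl-7-(triisopropylsilyloxy)-2H-chromene, via 4-chromanol 5 (not isolated)
Conditions: NaBH4, THF–MeOH, 0 °C to rt; then 4 M aq HCl, rt
Reagents that add atoms: none
Why: Borohydride reduction of the aryl ketone followed in the same flask by acid-catalysed E1 dehydration should work because the C4 benzylic cation is stabilised by O1 and the para silyloxy group, and the transient racemic C4 stereocentre disappears with the new C3=C4 bond.

Step 4
Reactants: 7 1-(4-hydroxy-2,6-dimethoxyphenyl)ethanone
Product: 8 1-[2,6-dimethoxy-4-(triisopropylsilyloxy)phenyl]ethanone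
Conditions: TIPSCl, imidazole, DMF, rt
Reagents that add atoms: triisopropylsilyl chloride, CC(C)[Si](Cl)(C(C)C)C(C)C
Why: The same phenol O-silylation masks the only acidic O–H of the ketone partner, so that tert-butoxide deprotonates the acetyl methyl group alone in step 5.

Step 5
Reactants: 6 6-bromo-2,2-dimethyl-7-(triisopropylsilyloxy)-2H-chromene; 8 1-[2,6-dimethoxy-4-(triisopropylsilyloxy)phenyl]ethanone (1.2 equiv)
Product: 9 1-[2,6-dimethoxy-4-(triisopropylsilyloxy)phenyl]-2-[2,2-dimethyl-7-(triisopropylsilyloxy)-2H-chromen-6-yl]ethanone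
Conditions: Pd2(dba)3 (2 mol %), XPhos (8 mol %), NaOtBu (2.2 equiv), toluene, 70 °C
Reagents that add atoms: none
Why: Buchwald–Hartwig-type palladium-catalysed α-arylation of the sodium enolate of methyl ketone 8 with aryl bromide 6 (oxidative addition, enolate transfer to palladium, reductive elimination) is reliable for electron-rich ortho-oxygenated aryl bromides with a bulky biarylphosphine and should stop at monoarylation because the product enolate is hindered and stabilised.

Step 6
Reactants: 9 1-[2,6-dimethoxy-4-(triisopropylsilyloxy)phenyl]-2-[2,2-dimethyl-7-(triisopropylsilyloxy)-2H-chromen-6-yl]ethanone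
Product: 11 1-[2,6-dimethoxy-4-(pivaloyloxy)phenyl]-2-[2,2-dimethyl-7-(pivaloyloxy)-2H-chromen-6-yl]ethanone, via bisphenol 10 (not isolated)
Conditions: TBAF (2.2 equiv), THF, 0 °C; then PivCl (3 equiv), Et3N, DMAP (cat.), 0 °C to rt
Reagents that add atoms: pivaloyl chloride, CC(C)(C)C(Cl)=O
Why: Fluoride desilylation gives the two tetrabutylammonium phenoxides, which undergo nucleophilic acyl substitution with pivaloyl chloride in the same flask, so the silyl ethers are exchanged under non-acidic conditions for base-cleavable esters that carry no C–H bond next to the phenolic oxygen.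

Step 7
Reactants: 11 1-[2,6-dimethoxy-4-(pivaloyloxy)phenyl]-2-[2,2-dimethyl-7-(pivaloyloxy)-2H-chromen-6-yl]ethanone
Product: 12 2-diazo-1-[2,6-dimethoxy-4-(pivaloyloxy)phenyl]-2-[2,2-dimethyl-7-(pivaloyloxy)-2H-chromen-6-yl]ethanone
Conditions: p-ABSA (1.3 equiv), DBU (1.5 equiv, added last), MeCN, 0 °C
Reagents that add atoms: 4-acetamidobenzenesulfonyl azide (p-ABSA), CC(=O)Nc1ccc(cc1)S(=O)(=O)N=[N+]=[N-]
Why: Regitz diazo transfer should succeed directly because the methylene of 11 is activated by both the carbonyl group and ring B, so DBU generates the enolate, which attacks the sulfonyl azide, and the adduct collapses to the diazo ketone and the sulfonamide.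

Step 8
Reactants: 12 2-diazo-1-[2,6-dimethoxy-4-(pivaloyloxy)phenyl]-2-[2,2-dimethyl-7-(pivaloyloxy)-2H-chromen-6-yl]ethanone
Product: 13 rac-3-[2,2-dimethyl-7-(pivaloyloxy)-2H-chromen-6-yl]-5-methoxy-7-(pivaloyloxy)chroman-4-one
Conditions: Rh2(esp)2 (1 mol %; esp = α,α,α′,α′-tetramethyl-1,3-benzenedipropanoate), CH2Cl2, 40 °C, 12 added by syringe pump over 4 h (final 0.01 M)
Reagents that add atoms: none
Why: Decomposition of the diazo group of 12 on Rh2(esp)2 should generate an aryl-stabilised (donor–acceptor) rhodium carbenoid at C3, whose electrophilic carbon inserts into a C–H bond of a neighbouring methoxy group in a concerted, hydride-shift-like event that forms C2–C3. The closest known reaction type is the dirhodium-carboxylate-catalysed intramolecular C–H insertion of 2-alkoxyaryl α-diazo ketones next to the ether oxygen, which gives chroman-4-ones. Ring C closes as a six-membered ring by 1,6-insertion (C3 and the methyl carbon C2 are linked through C4, C4a, C8a and O1), helped by the two ortho substituents, which turn the aroyl group out of the ring plane and bring a methoxy group above the carbenoid. The new stereocentre C3 forms as a racemate because substrate and catalyst are achiral, and no control is needed since step 9 makes C3 trigonal. The step needs chemoselectivity for C–H insertion over five-membered oxonium ylide formation with methyl shift, carbonyl ylide formation at the 2'-ester, Wolff rearrangement, and bimolecular carbene dimerisation or cyclopropanation of the ring D alkene: the stabilised carbenoid is selective and slow to rearrange, methyl migrates poorly so ylide formation can revert, the 2'-pivalate offers no C–H bond next to oxygen (an ether there would be inserted with five-ring closure) and only a weak, hindered carbonyl donor, and slow addition at high dilution with a bulky chelating carboxylate catalyst disfavours bimolecular paths. Site selectivity is built in, because no other C–H bond next to oxygen can reach C3 and either methoxy group gives the same product.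

Step 9
Reactants: 13 rac-3-[2,2-dimethyl-7-(pivaloyloxy)-2H-chromen-6-yl]-5-methoxy-7-(pivaloyloxy)chroman-4-one
Product: 14 3-[2,2-dimethyl-7-(pivaloyloxy)-2H-chromen-6-yl]-5-methoxy-7-(pivaloyloxy)-4H-chromen-4-one
Conditions: DDQ (2 equiv), 1,4-dioxane, 100 °C
Reagents that add atoms: none
Why: DDQ dehydrogenation of the chroman-4-one (enolisation, hydride abstraction from C2 assisted by O1, proton loss) is an established isoflavanone-to-isoflavone oxidation that removes the C3 stereocentre and should leave the 2,2-dimethylchromene, which has no hydrogen at its C2, untouched.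

Step 10
Reactants: 14 3-[2,2-dimethyl-7-(pivaloyloxy)-2H-chromen-6-yl]-5-methoxy-7-(pivaloyloxy)-4H-chromen-4-one
Product: 15 3-[2,2-dimethyl-7-(pivaloyloxy)-2H-chromen-6-yl]-5-hydroxy-7-(pivaloyloxy)-4H-chromen-4-one
Conditions: BCl3 (1 M in CH2Cl2, 2.5 equiv), CH2Cl2, −78 to 0 °C; then ice-water
Reagents that add atoms: none
Why: In this chelation-controlled Lewis-acid demethylation BCl3 binds between the C4 carbonyl and the peri 5-methoxy oxygen and chloride removes the methyl group, a standard selective cleavage that spares aryl pivalates, while the low temperature and the electron-withdrawing esters on rings A and B should protect the acid-sensitive ring D alkene.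

Step 11
Reactants: 15 3-[2,2-dimethyl-7-(pivaloyloxy)-2H-chromen-6-yl]-5-hydroxy-7-(pivaloyloxy)-4H-chromen-4-one
Product: 16 eriosemaone D (5,7-dihydroxy-3-(7-hydroxy-2,2-dimethyl-2H-chromen-6-yl)-4H-chromen-4-one)
Conditions: K2CO3 (3 equiv), MeOH, rt, argon
Reagents that add atoms: none
Why: Base-mediated transesterification (methanolysis) of the two aryl pivalates by methoxide formed from K2CO3 in methanol should release the 7- and 2'-phenols under conditions that the chromone (deactivated as its phenoxide) and the chromene tolerate.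

Compound list
1 | 4-bromoresorcinol (4-bromobenzene-1,3-diol) | Oc1ccc(Br)c(O)c1 | starting material
2 | 3-methylbut-2-enoic acid | CC(C)=CC(=O)O | starting material
3 | 6-bromo-7-hydroxy-2,2-dimethylchroman-4-one | CC1(C)CC(=O)c2cc(Br)c(O)cc2O1 | intermediate
4 | 6-bromo-2,2-dimethyl-7-(triisopropylsilyloxy)chroman-4-one | CC1(C)CC(=O)c2cc(Br)c(O[Si](C(C)C)(C(C)C)C(C)C)cc2O1 | intermediate
5 | rac-6-bromo-2,2-dimethyl-7-(triisopropylsilyloxy)chroman-4-ol (racemic at C4, formed in the flask) | CC1(C)CC(O)c2cc(Br)c(O[Si](C(C)C)(C(C)C)C(C)C)cc2O1 | intermediate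
6 | 6-bromo-2,2-dimethyl-7-(triisopropylsilyloxy)-2H-chromene | CC1(C)C=Cc2cc(Br)c(O[Si](C(C)C)(C(C)C)C(C)C)cc2O1 | intermediate
7 | 1-(4-hydroxy-2,6-dimethoxyphenyl)ethanone | CC(=O)c1c(OC)cc(O)cc1OC | starting material
8 | 1-[2,6-dimethoxy-4-(triisopropylsilyloxy)phenyl]ethanone | CC(=O)c1c(OC)cc(O[Si](C(C)C)(C(C)C)C(C)C)cc1OC | intermediate
9 | 1-[2,6-dimethoxy-4-(triisopropylsilyloxy)phenyl]-2-[2,2-dimethyl-7-(triisopropylsilyloxy)-2H-chromen-6-yl]ethanone | COc1cc(O[Si](C(C)C)(C(C)C)C(C)C)cc(OC)c1C(=O)Cc1cc2C=CC(C)(C)Oc2cc1O[Si](C(C)C)(C(C)C)C(C)C | intermediate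
10 | 1-(4-hydroxy-2,6-dimethoxyphenyl)-2-(7-hydroxy-2,2-dimethyl-2H-chromen-6-yl)ethanone (present in the flask as its bis(tetrabutylammonium) phenoxide) | COc1cc(O)cc(OC)c1C(=O)Cc1cc2C=CC(C)(C)Oc2cc1O | intermediate
11 | 1-[2,6-dimethoxy-4-(pivaloyloxy)phenyl]-2-[2,2-dimethyl-7-(pivaloyloxy)-2H-chromen-6-yl]ethanone | COc1cc(OC(=O)C(C)(C)C)cc(OC)c1C(=O)Cc1cc2C=CC(C)(C)Oc2cc1OC(=O)C(C)(C)C | intermediate
12 | 2-diazo-1-[2,6-dimethoxy-4-(pivaloyloxy)phenyl]-2-[2,2-dimethyl-7-(pivaloyloxy)-2H-chromen-6-yl]ethanone | COc1cc(OC(=O)C(C)(C)C)cc(OC)c1C(=O)C(=[N+]=[N-])c1cc2C=CC(C)(C)Oc2cc1OC(=O)C(C)(C)C | intermediate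
13 | rac-3-[2,2-dimethyl-7-(pivaloyloxy)-2H-chromen-6-yl]-5-methoxy-7-(pivaloyloxy)chroman-4-one (racemic at C3) | COc1cc(OC(=O)C(C)(C)C)cc2OCC(c3cc4C=CC(C)(C)Oc4cc3OC(=O)C(C)(C)C)C(=O)c12 | intermediate
14 | 3-[2,2-dimethyl-7-(pivaloyloxy)-2H-chromen-6-yl]-5-methoxy-7-(pivaloyloxy)-4H-chromen-4-one | COc1cc(OC(=O)C(C)(C)C)cc2occ(-c3cc4C=CC(C)(C)Oc4cc3OC(=O)C(C)(C)C)c(=O)c12 | intermediate
15 | 3-[2,2-dimethyl-7-(pivaloyloxy)-2H-chromen-6-yl]-5-hydroxy-7-(pivaloyloxy)-4H-chromen-4-one | Oc1cc(OC(=O)C(C)(C)C)cc2occ(-c3cc4C=CC(C)(C)Oc4cc3OC(=O)C(C)(C)C)c(=O)c12 | intermediate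
16 | eriosemaone D, 5,7-dihydroxy-3-(7-hydroxy-2,2-dimethyl-2H-chromen-6-yl)-4H-chromen-4-one (no stereocentre) | CC1(C)C=Cc2cc(-c3coc4cc(O)cc(O)c4c3=O)c(O)cc2O1 | target

Total step count: 11 steps.
Longest linear sequence: 10 steps (1 to 16 through steps 1–3 and 5–11); step 4 prepares the ketone partner on a one-step branch.

Steps most likely to fail

Step 8. The carbenoid may be diverted before it inserts. Possible diversions are attack of the methoxy oxygen with methyl migration, capture by the carbonyl of the neighbouring pivalate, and bimolecular consumption by dimerisation or addition to the ring D alkene. The fallback uses classical isoflavone chemistry, sets out from 11 and comes back to the route at 14. Chelation-controlled mono-demethylation of 11 with BCl3 (1.1 equiv, CH2Cl2, −78 °C) should give 1-[2-hydroxy-6-methoxy-4-(pivaloyloxy)phenyl]-2-[2,2-dimethyl-7-(pivaloyloxy)-2H-chromen-6-yl]ethanone F1. Heating F1 with N,N-dimethylformamide dimethyl acetal in toluene at 90 °C should give the enaminone 3-(dimethylamino)-1-[2-hydroxy-6-methoxy-4-(pivaloyloxy)phenyl]-2-[2,2-dimethyl-7-(pivaloyloxy)-2H-chromen-6-yl]prop-2-en-1-one F2 (either alkene geometry serves). F2 should cyclise in the same flask through the free phenol with loss of dimethylamine to isoflavone 14, so steps 7–9 are bypassed.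

Step 7. The enolate of 11 may transfer the 2'-pivaloyl group to its own carbon or oxygen before it meets the azide, or the hindered enolate may react too slowly. The fallback reorders the protecting-group exchange so that no ester is present during diazo transfer; it sets out from 9 and comes back at 12. Diazo transfer to 9 (p-ABSA, DBU, MeCN, 0 °C) should give 2-diazo-1-[2,6-dimethoxy-4-(triisopropylsilyloxy)phenyl]-2-[2,2-dimethyl-7-(triisopropylsilyloxy)-2H-chromen-6-yl]ethanone F3. TBAF in THF at 0 °C should then release 2-diazo-1-(4-hydroxy-2,6-dimethoxyphenyl)-2-(7-hydroxy-2,2-dimethyl-2H-chromen-6-yl)ethanone F4 as its bisphenoxide. F4 is kept basic and acylated at once with pivaloyl chloride to give 12.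

Step 10. The Lewis acid, or hydrogen chloride formed on quenching, may attack ring D by addition to the alkene, opening of the pyran ether or cationic oligomerisation, or the demethylation may stall at the temperature the chromene tolerates. The fallback replaces the acidic cleavage by an anionic one that also removes the esters; it sets out from 14 and comes back at the target 16. Sodium ethanethiolate (excess) in DMF at rt should first cleave both pivalates by thiolysis to give 7-hydroxy-3-(7-hydroxy-2,2-dimethyl-2H-chromen-6-yl)-5-methoxy-4H-chromen-4-one F5 as its phenoxide. Warming to about 100 °C should then remove the only remaining methyl group by SN2 attack of thiolate on the carbonyl-activated 5-methyl ether, and acidification should give 16.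

Further compounds
F1 | step 8 | 1-[2-hydroxy-6-methoxy-4-(pivaloyloxy)phenyl]-2-[2,2-dimethyl-7-(pivaloyloxy)-2H-chromen-6-yl]ethanone | COc1cc(OC(=O)C(C)(C)C)cc(O)c1C(=O)Cc1cc2C=CC(C)(C)Oc2cc1OC(=O)C(C)(C)C
F2 | step 8 | 3-(dimethylamino)-1-[2-hydroxy-6-methoxy-4-(pivaloyloxy)phenyl]-2-[2,2-dimethyl-7-(pivaloyloxy)-2H-chromen-6-yl]prop-2-en-1-one (alkene geometry not defined) | COc1cc(OC(=O)C(C)(C)C)cc(O)c1C(=O)C(=CN(C)C)c1cc2C=CC(C)(C)Oc2cc1OC(=O)C(C)(C)C
F3 | step 7 | 2-diazo-1-[2,6-dimethoxy-4-(triisopropylsilyloxy)phenyl]-2-[2,2-dimethyl-7-(triisopropylsilyloxy)-2H-chromen-6-yl]ethanone | COc1cc(O[Si](C(C)C)(C(C)C)C(C)C)cc(OC)c1C(=O)C(=[N+]=[N-])c1cc2C=CC(C)(C)Oc2cc1O[Si](C(C)C)(C(C)C)C(C)C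
F4 | step 7 | 2-diazo-1-(4-hydroxy-2,6-dimethoxyphenyl)-2-(7-hydroxy-2,2-dimethyl-2H-chromen-6-yl)ethanone | COc1cc(O)cc(OC)c1C(=O)C(=[N+]=[N-])c1cc2C=CC(C)(C)Oc2cc1O
F5 | step 10 | 7-hydroxy-3-(7-hydroxy-2,2-dimethyl-2H-chromen-6-yl)-5-methoxy-4H-chromen-4-one | COc1cc(O)cc2occ(-c3cc4C=CC(C)(C)Oc4cc3O)c(=O)c12
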